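## Structural features

Compound 29 is a single carbocycle, a cyclohex-2-en-1-one. The ring is numbered C1 (propanoyloxy carbinol), C2=C3 (C3 carries the hydroxymethyl carbon C7), C4 (ketone), C5 (carbinol esterified by (E)-4-hydroxy-2-methylbut-2-enoic acid) and C6 (isopropyl methine). The three stereocentres C1 (S), C6 (S) and C5 (R) are contiguous: the C1 oxygen is cis to the isopropyl group, the C5 oxygen is trans to it, so the two ester oxygens are trans to each other. The C1 ester is the leaving group of a γ-acyloxy enone (its loss opens the way to a dienone and a phenol), and C5 is α to the ketone and epimerisable. The two esters are different and can migrate to any free neighbouring hydroxyl, and two primary allylic alcohols must be freed at the end without base. The ring itself is not the difficulty. The difficulty is to tell apart three oxygen functions on C1, C4 and C5 (two different acyl groups and a ketone) around the carbon-substituted C6, while a hydroxymethyl group sits on the α-carbon of the enone. The key step uses the C3–C4 ring bond, which joins the alkene carbon C3 to the carbonyl carbon C4. With C3 as a Z alkenyl iodide and C4 as an aldehyde, this bond closes the ring with C2=C3 and C7 already in place.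

## Logic of the disconnections

29 ⇒ 28. The O–Si bonds at C7 and at the side-chain terminus are cut. Both primary allylic alcohols stay masked until the last step, so neither can accept a migrating acyl group. The gain is a fully protected diester; the demand is one non-basic fluoride step that a γ-acyloxy enone tolerates.

28 ⇒ 22 + 26. The C5–O acyl bond is cut. The enoate would not survive the hydride and organometallic steps of the chain synthesis, so it enters late as a separate five-carbon piece. The demand is acylation of a hindered α-ketol without epimerising C5 or eliminating the C1 ester.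

26 ⇒ 25 ⇒ 23 + 24. The ethyl ester C–O bond and then the trisubstituted C=C of the side chain are cut. An olefination fixes the E geometry and the position of the oxygen in one operation, which allylic functionalisation of a tiglate does not guarantee. The demand is E selectivity and survival of the silyl ether on hydrolysis.

22 ⇒ 21 ⇒ 20. The C5 O–Si bond is restored and the C4 ketone is taken back to a carbinol. A carbinol at C4 is what a carbonyl addition delivers, and its configuration does not matter. The demand is oxidation without disturbing C5, and cleavage of a secondary triethylsilyl ether beside a primary tert-butyldiphenylsilyl ether.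

20 ⇒ 18. The C3–C4 ring bond is cut (key step). It is the only ring bond that joins an sp2 carbon to the oxidised C4. Cutting it turns the ring into a seven-carbon chain that already holds C1, C5, C6, the alkene and C7, so all stereochemistry becomes an acyclic problem. The demand is an alkenyl metal that adds to an aldehyde but leaves esters alone, a Z alkene that holds C3 cis to C1, and no stereocontrol at C4.

18 ⇒ 17 ⇒ 16 ⇒ 15. The C4 aldehyde is taken back to the alcohol, then to its 4-methoxybenzyl ether, and the C1–O acyl bond is cut. The aldehyde is made last because it is the most sensitive group, and the propanoate goes on as soon as the C1 hydroxyl has done its directing work. The demand is neutral, buffered conditions throughout.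

15 ⇒ 13. The C3–I and C2–H bonds are cut, which returns the alkene to an alkyne. A propargylic alcohol is the most direct source of a Z-configured trisubstituted iodoalkene. The demand is that hydride goes to C2 and the metal to C3, with trans addition, and that the C7 oxygen is not eliminated.

13 ⇒ 12. The C1–H bond is cut (carbinol to ketone). This leaves C1 to a reagent-controlled reduction. The demand is that the catalyst overrides the neighbouring C6 centre.

12 ⇒ 8 + 10, and 10 ⇒ 9. The C1–C2 bond is cut between an acyl donor and an acetylide; the O–Si bond of 10 leads to 9. The chain falls into a four-carbon stereodiad and a three-carbon alkyne that brings C2, C3 and C7. The demand is single addition without enolising C6.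

8 ⇒ 7 ⇒ 6. The C5 O–Si bond and the amide C–N bond are cut, which returns the acyl group to the auxiliary. The free C5 hydroxyl is kept for the amide exchange because it directs the aluminium reagent to the right carbonyl.

6 ⇒ 3 + 4, and 3 ⇒ 1 + 2. The C5–C6 bond is cut (aldol), then the N–acyl bond. The C5/C6 relationship is syn in the open chain, which is the native outcome of a boron imide aldol. The demand is a Z enolate and facial control by the auxiliary; the (R)-auxiliary gives the required absolute sense.

## Other disconnections considered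

Alternative 1: The two C–O bonds at C1 and C4 are cut together (retro [4+2]). This leads to the diene (S)-2-[(tert-butyldimethylsilyloxy)methyl]-5-isopropylcyclohexa-1,3-diene (A2), a 7-oxygenated α-phellandrene, and oxygen.
- Forward: sensitised photo-oxygenation would give the endoperoxide A1. Base-induced Kornblum–DeLaMare opening would then give the hydroxy enone A3, with the C4 ketone, the C1 hydroxyl and C7 in place.
- In favour: the whole p-menthane skeleton, C7 and C6 included, is bought rather than built. Two oxygens enter in one concerted suprafacial step. The sequence is probably close to the biogenesis.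
- Against: oxygen should add anti to the isopropyl group, so A1 and A3 carry the C1 oxygen trans to isopropyl, while 29 needs it cis. C1 must therefore be inverted, for instance by Mitsunobu esterification with propanoic acid on an elimination-prone γ-hydroxy enone. A single remote isopropyl group gives only moderate facial bias. The peroxide can open at either bridgehead hydrogen, both of which are allylic. The C5 oxygen must be added late by enolate oxidation of a base-labile γ-acyloxy enone. Dienes such as A2 isomerise and aromatise easily.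
- Comparison: on step economy this route is the better one, perhaps ten steps against fifteen in the longest line of the chosen plan. As a bond-forming event the cycloaddition is the equal of the chromium-mediated closure. The chosen plan is better on stereochemical security: C1, C5 and C6 are each set by a reagent-controlled step and none needs inversion or late enolate chemistry.

Alternative 2: The C2–C3 ring bond is cut. This leads to a methyl hex-5-enopyranoside, A5, with a 3-C-isopropyl branch and the gulo arrangement at sugar C2–C4.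
- Forward: catalytic Hg(OCOCF3)2 in aqueous acetone would bring about the Ferrier carbocyclisation. After oxymercuration of the enol ether and ring opening, the sugar C6 carbon adds as an enolate to the unmasked sugar C1 carbonyl, giving the β-hydroxy cyclohexanone A4.
- In favour: C1, C5 and C6 come from the sugar, with no enantioselective reagent. The C1 and C5 oxygens arrive already differentiated as 4-methoxybenzyl and silyl ethers. The β-hydroxy ketone can be dehydrated directly to the C2=C3 enone.
- Against: a C-isopropyl branch with the correct configuration must be installed on a pyranoside, and two centres of a glucose precursor must be inverted. That takes many steps and protecting-group changes. A4 has no C7, so the hydroxymethyl group must be added afterwards (Morita–Baylis–Hillman reaction with formaldehyde) to an enone that carries a γ leaving group. A mercury salt is needed.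
- Comparison: on the origin of absolute configuration it is the equal of the chosen plan, or better, since it relies on the chiral pool and not on a catalyst. On oxygen differentiation the two are equal. The carbocyclisation is as dependable a ring closure as the one chosen. On step count it is clearly worse, well over twenty steps by estimate, and it places C7 late where the chosen plan carries it in from propargyl alcohol.

Alternative 3: The C5–C6 bond is cut. This leads to the acyclic Z-configured ketoaldehyde A7, with the C1 silyloxy stereocentre, a C6=CMe2 alkene and a C4/C5 1,2-dicarbonyl.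
- Forward: a Lewis acid such as Sc(OTf)3 would trigger an isopulegol-type carbonyl-ene closure. The C5 aldehyde accepts C6 and an allylic hydrogen, giving the all-trans hydroxy enone A6 with an isopropenyl group on C6.
- In favour: one step makes the ring, a C–C bond and two stereocentres (C5 and C6) from a single stereocentre. The enone, C7 and the C5 hydroxyl are all in place, and A7 is short to prepare.
- Against: the all-trans product has the C1 oxygen trans to the C6 substituent, so C1 again needs inversion (Mitsunobu with propanoic acid after desilylation). The isopropenyl group must be hydrogenated selectively beside the ring enone and, depending on timing, the side-chain alkene. The 1,2-dicarbonyl is prone to hydration and self-condensation. The Z enone may isomerise under the Lewis acid.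
- Comparison: in stereocentres created per step and in probable length this route is better, because the chosen key step creates no lasting stereocentre. Both plans close the ring with C2=C3 and C7 already present, so they are equal on that point. The chosen plan is better on robustness: its cyclisation precursor is a stable, fully defined compound, and no centre depends on 1,3-induction, on an inversion or on a chemoselective hydrogenation.

Key step: step 12

Remarks and assumptions:
- Locants C1–C7 in the discussion are those of the ring of 29; systematic names of acyclic compounds carry chain locants.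
- The descriptors at C1 (R in 13–18, S in 20–29) and at C6 (R in 6–12 and 22, S elsewhere) change only through CIP priorities. The spatial arrangement is that of 29 throughout.
- The alkenyl iodide is Z (iodine cis to C1), the only geometry that lets C3 reach C4.
- Step 12 is expected to give both C4 epimers of 20. The list shows the 4R epimer, and the mixture is oxidised as such in step 13.
- Compounds 4, 23 and 24 are treated as purchasable. The side-chain acid is therefore built by olefination and not by allylic functionalisation of a tiglate, whose regiochemistry is less secure.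

## Route

Step 1
Reactants: 1 (R)-4-benzyl-1,3-oxazolidin-2-one; 2 3-methylbutanoyl chloride (isovaleryl chloride)
Product: 3 (R)-4-benzyl-3-(3-methylbutanoyl)-1,3-oxazolidin-2-one
Conditions: Et3N, DMAP (cat.), CH2Cl2, 0 °C → rt
Reagents that add atoms: none
Why: DMAP-catalysed N-acylation of the oxazolidinone by the acid chloride; the auxiliary stereocentre is not touched.

Step 2
Reactants: 3 (R)-4-benzyl-3-(3-methylbutanoyl)-1,3-oxazolidin-2-one; 4 2-(4-methoxybenzyloxy)acetaldehyde
Product: 6 (R)-4-benzyl-3-[(2R,3R)-3-hydroxy-4-(4-methoxybenzyloxy)-2-isopropylbutanoyl]-1,3-oxazolidin-2-one, via Z-dibutylboron enolate 5 (not isolated)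
Conditions: Bu2BOTf, i-Pr2NEt, CH2Cl2, −78 → 0 °C; 4, −78 → 0 °C; pH 7 buffer (NaH2PO4/Na2HPO4), MeOH, H2O2, 0 °C
Reagents that add atoms: dibutylboron triflate, CCCCB(CCCC)OS(=O)(=O)C(F)(F)F (boron and butyl groups are held only in 5)
Why: Evans syn aldol: the Z boron enolate 5 reacts through a Zimmerman–Traxler chair with the imide dipoles opposed, so the aldehyde approaches the face away from the benzyl group; this sets C6 and C5 in the syn sense with the absolute configuration fixed by the (R)-auxiliary, and boron does not chelate the α-alkoxy aldehyde.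

Step 3
Reactants: 6 (R)-4-benzyl-3-[(2R,3R)-3-hydroxy-4-(4-methoxybenzyloxy)-2-isopropylbutanoyl]-1,3-oxazolidin-2-one
Product: 7 (2R,3R)-3-hydroxy-N-methoxy-4-(4-methoxybenzyloxy)-N-methyl-2-isopropylbutanamide
Conditions: MeNH(OMe)·HCl, AlMe3, THF, −15 → 0 °C; aq. potassium sodium tartrate
Reagents that add atoms: N,O-dimethylhydroxylamine hydrochloride, CNOC.Cl
Why: Weinreb transamination with an aluminium amide; the free C5 hydroxyl binds aluminium and steers attack to the exocyclic carbonyl, so the auxiliary is released intact and C6 is not epimerised.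

Step 4
Reactants: 7 (2R,3R)-3-hydroxy-N-methoxy-4-(4-methoxybenzyloxy)-N-methyl-2-isopropylbutanamide
Product: 8 (2R,3R)-N-methoxy-4-(4-methoxybenzyloxy)-N-methyl-2-isopropyl-3-(triethylsilyloxy)butanamide
Conditions: TESOTf, 2,6-lutidine, CH2Cl2, −78 → 0 °C
Reagents that add atoms: triethylsilyl triflate, CC[Si](CC)(CC)OS(=O)(=O)C(F)(F)F
Why: Silylation of the secondary C5 hydroxyl; triethylsilyl survives all steps up to the enone and can later be removed beside the primary tert-butyldiphenylsilyl ether, and a silyl ether (unlike an ester) cannot shift to the C4 oxygen formed in step 12.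

Step 5
Reactants: 9 prop-2-yn-1-ol
Product: 10 tert-butyl(diphenyl)(prop-2-yn-1-yloxy)silane
Conditions: TBDPSCl, imidazole, CH2Cl2, 0 °C → rt
Reagents that add atoms: tert-butyl(chloro)diphenylsilane, CC(C)(C)[Si](Cl)(c1ccccc1)c1ccccc1
Why: Silylation of a primary alcohol; the bulky, poorly leaving silyloxy group at C7 is chosen to resist hydride, chromium and mild acid.

Step 6
Reactants: 8 (2R,3R)-N-methoxy-4-(4-methoxybenzyloxy)-N-methyl-2-isopropyl-3-(triethylsilyloxy)butanamide; 10 tert-butyl(diphenyl)(prop-2-yn-1-yloxy)silane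
Product: 12 (5R,6R)-1-(tert-butyldiphenylsilyloxy)-5-isopropyl-7-(4-methoxybenzyloxy)-6-(triethylsilyloxy)hept-2-yn-4-one, via lithium acetylide 11 (not isolated)
Conditions: 10, n-BuLi, THF, −78 °C; then 8, −78 → −20 °C; cold aq. NH4Cl
Reagents that add atoms: n-butyllithium, [Li]CCCC (lithium is held only in 11)
Why: Weinreb ketone synthesis: the acetylide adds once and the chelated tetrahedral adduct collapses only on quench, so there is no over-addition and the C6 centre is never exposed as an enolisable ynone to base.

Step 7
Reactants: 12 (5R,6R)-1-(tert-butyldiphenylsilyloxy)-5-isopropyl-7-(4-methoxybenzyloxy)-6-(triethylsilyloxy)hept-2-yn-4-one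
Product: 13 (4R,5S,6R)-1-(tert-butyldiphenylsilyloxy)-5-isopropyl-7-(4-methoxybenzyloxy)-6-(triethylsilyloxy)hept-2-yn-4-ol
Conditions: Ru[(R,R)-TsNCH(Ph)CH(Ph)NH](p-cymene) (5 mol %), i-PrOH, rt
Reagents that add atoms: none
Why: Noyori asymmetric transfer hydrogenation of an alkynyl ketone: the Ru–H/N–H pair delivers H2 through a six-membered transition state in which the alkynyl group takes the place of the aryl group of aryl ketones, so the (R,R) catalyst should give the 4R carbinol (C1) by reagent control; the neutral medium spares the silyl ethers and the C6 centre.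

Step 8
Reactants: 13 (4R,5S,6R)-1-(tert-butyldiphenylsilyloxy)-5-isopropyl-7-(4-methoxybenzyloxy)-6-(triethylsilyloxy)hept-2-yn-4-ol
Product: 15 (2Z,4R,5S,6R)-1-(tert-butyldiphenylsilyloxy)-2-iodo-5-isopropyl-7-(4-methoxybenzyloxy)-6-(triethylsilyloxy)hept-2-en-4-ol, via cyclic alkenylaluminate 14 (not isolated)
Conditions: NaAlH2(OCH2CH2OMe)2, THF, 0 °C; EtOAc, −78 °C; then I2, THF, −78 → 0 °C; aq. potassium sodium tartrate/Na2S2O3
Reagents that add atoms: sodium bis(2-methoxyethoxy)aluminium dihydride, [Na+].COCCO[AlH2-]OCCOC (aluminium, sodium and alkoxy groups are held only in 14); iodine, II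
Why: Hydroxyl-directed trans-hydroalumination: the C1 alkoxyaluminium hydride delivers hydride to C2 and leaves aluminium on C3 in a five-membered ring, cis to C1; iodinolysis with retention gives the Z iodide, and the silyl ethers cannot compete as directing groups.

Step 9
Reactants: 15 (2Z,4R,5S,6R)-1-(tert-butyldiphenylsilyloxy)-2-iodo-5-isopropyl-7-(4-methoxybenzyloxy)-6-(triethylsilyloxy)hept-2-en-4-ol
Product: 16 (2Z,4R,5S,6R)-1-(tert-butyldiphenylsilyloxy)-2-iodo-5-isopropyl-7-(4-methoxybenzyloxy)-6-(triethylsilyloxy)hept-2-en-4-yl propanoate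
Conditions: (EtCO)2O, Et3N, DMAP (cat.), CH2Cl2, 0 °C → rt
Reagents that add atoms: propanoic anhydride, CCC(=O)OC(=O)CC
Why: DMAP-catalysed acylation of the secondary allylic alcohol with retention at C1; it is done only now because the hydride reagent of step 8 would have reduced the ester.

Step 10
Reactants: 16 (2Z,4R,5S,6R)-1-(tert-butyldiphenylsilyloxy)-2-iodo-5-isopropyl-7-(4-methoxybenzyloxy)-6-(triethylsilyloxy)hept-2-en-4-yl propanoate
Product: 17 (2R,3S,4R,5Z)-7-(tert-butyldiphenylsilyloxy)-1-hydroxy-6-iodo-3-isopropyl-2-(triethylsilyloxy)hept-5-en-4-yl propanoate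
Conditions: DDQ, CH2Cl2/pH 7 buffer (NaH2PO4/Na2HPO4) 10:1, 0 °C
Reagents that add atoms: none
Why: Oxidative cleavage of the 4-methoxybenzyl ether (benzylic hydride abstraction, hydrolysis of the oxocarbenium ion); the buffered neutral medium leaves both silyl ethers, the ester and the alkenyl iodide alone.

Step 11
Reactants: 17 (2R,3S,4R,5Z)-7-(tert-butyldiphenylsilyloxy)-1-hydroxy-6-iodo-3-isopropyl-2-(triethylsilyloxy)hept-5-en-4-yl propanoate
Product: 18 (2R,3S,4R,5Z)-7-(tert-butyldiphenylsilyloxy)-6-iodo-3-isopropyl-1-oxo-2-(triethylsilyloxy)hept-5-en-4-yl propanoate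
Conditions: Dess–Martin periodinane, NaHCO3, CH2Cl2, 0 °C → rt
Reagents that add atoms: none
Why: Dess–Martin oxidation of the primary alcohol to the aldehyde under buffered, non-basic conditions, so the α-silyloxy centre C5 keeps its configuration.

Step 12
Reactants: 18 (2R,3S,4R,5Z)-7-(tert-butyldiphenylsilyloxy)-6-iodo-3-isopropyl-1-oxo-2-(triethylsilyloxy)hept-5-en-4-yl propanoate
Product: 20 (1S,4R,5R,6S)-3-[(tert-butyldiphenylsilyloxy)methyl]-4-hydroxy-6-isopropyl-5-(triethylsilyloxy)cyclohex-2-en-1-yl propanoate (with its 4S epimer), via alkenylchromium dichloride 19 (not isolated)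
Conditions: CrCl2 (8 equiv), NiCl2 (1 mol % of the CrCl2), degassed DMSO, 0.005 M, rt; aq. NH4Cl
Reagents that add atoms: chromium dichloride, Cl[Cr]Cl (chromium and chloride are held only in 19)
Why: CrCl2 reduces NiCl2 to zerovalent nickel, which inserts into the C3–I bond with retention of the Z geometry; the alkenyl group then passes to trivalent chromium to give 19 and nickel returns to the cycle. The alkenylchromium adds to the C4 aldehyde, and the strong chromium–oxygen bond of the alkoxide makes the addition irreversible until aqueous work-up frees 20. The closest known reaction type is the intramolecular Nozaki–Hiyama–Kishi cyclisation of iodoalkenyl aldehydes to cycloalkenols. The six-membered ring closes in the 6-exo-trig mode with respect to the carbonyl group, with C2=C3 ending up inside the ring. The only new stereocentre is C4; a Felkin-type approach anti to the C5 silyloxy group should favour one epimer, but no control is needed because step 13 removes this centre. The step needs chemoselectivity (aldehyde over the ester, no loss of the C7 silyloxy group, no ionisation of the allylic propanoate), which rests on the low basicity and aldehyde selectivity of alkenylchromium reagents and on the faster insertion of nickel into the C–I bond. Ring closure over dimerisation rests on the Z geometry from step 8, which holds C3 cis to C1 and within reach of C4, and on high dilution.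

Step 13
Reactants: 20 (1S,4R,5R,6S)-3-[(tert-butyldiphenylsilyloxy)methyl]-4-hydroxy-6-isopropyl-5-(triethylsilyloxy)cyclohex-2-en-1-yl propanoate (both C4 epimers)
Product: 21 (1S,5R,6S)-3-[(tert-butyldiphenylsilyloxy)methyl]-6-isopropyl-4-oxo-5-(triethylsilyloxy)cyclohex-2-en-1-yl propanoate
Conditions: Dess–Martin periodinane, NaHCO3, CH2Cl2, 0 °C → rt
Reagents that add atoms: none
Why: Dess–Martin oxidation of the allylic carbinol; both C4 epimers converge on one enone, and the buffered medium avoids epimerisation at C5 and elimination of the C1 ester.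

Step 14
Reactants: 21 (1S,5R,6S)-3-[(tert-butyldiphenylsilyloxy)methyl]-6-isopropyl-4-oxo-5-(triethylsilyloxy)cyclohex-2-en-1-yl propanoate
Product: 22 (1S,5R,6R)-3-[(tert-butyldiphenylsilyloxy)methyl]-5-hydroxy-6-isopropyl-4-oxocyclohex-2-en-1-yl propanoate
Conditions: AcOH/THF/H2O (3:1:1), rt
Reagents that add atoms: none
Why: Acid-catalysed hydrolysis of the triethylsilyl ether; the primary tert-butyldiphenylsilyl ether is far more stable to aqueous acetic acid, and no base is present to epimerise the α-ketol or shift the propanoate (which is trans to the C5 hydroxyl).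

Step 15
Reactants: 23 2-(tert-butyldimethylsilyloxy)acetaldehyde; 24 ethyl 2-(triphenyl-λ5-phosphanylidene)propanoate
Product: 25 ethyl (E)-4-(tert-butyldimethylsilyloxy)-2-methylbut-2-enoate
Conditions: CH2Cl2, rt
Reagents that add atoms: none
Why: Wittig olefination with a stabilised α-methyl ylide, which is E-selective for trisubstituted enoates and places the oxygen at C4 of the side chain without ambiguity.

Step 16
Reactants: 25 ethyl (E)-4-(tert-butyldimethylsilyloxy)-2-methylbut-2-enoate
Product: 26 (E)-4-(tert-butyldimethylsilyloxy)-2-methylbut-2-enoic acid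
Conditions: LiOH, THF/H2O (3:1), 0 °C → rt; then 0.5 M HCl to pH 4, 0 °C
Reagents that add atoms: lithium hydroxide, [Li+].[OH-]
Why: Saponification of the ethyl ester; the primary silyl ether is stable to hydroxide at room temperature, and the cold acidification to pH 4 avoids desilylation.

Step 17
Reactants: 22 (1S,5R,6R)-3-[(tert-butyldiphenylsilyloxy)methyl]-5-hydroxy-6-isopropyl-4-oxocyclohex-2-en-1-yl propanoate; 26 (E)-4-(tert-butyldimethylsilyloxy)-2-methylbut-2-enoic acid
Product: 28 (1S,5R,6S)-3-[(tert-butyldiphenylsilyloxy)methyl]-6-isopropyl-4-oxo-1-(propanoyloxy)cyclohex-2-en-5-yl (E)-4-(tert-butyldimethylsilyloxy)-2-methylbut-2-enoate, via mixed anhydride 27 (not isolated)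
Conditions: 26, 2,4,6-Cl3C6H2COCl, Et3N, toluene, rt; then 22, DMAP, toluene, 0 °C → rt
Reagents that add atoms: 2,4,6-trichlorobenzoyl chloride, O=C(Cl)c1c(Cl)cc(Cl)cc1Cl (held only in 27)
Why: Yamaguchi esterification: DMAP attacks the less hindered enoyl carbonyl of 27 and the acylpyridinium acylates the C5 hydroxyl with retention; the E enoate is the stable geometry, and the trans C5 ester is the stable epimer beside the isopropyl group.

Step 18
Reactants: 28 (1S,5R,6S)-3-[(tert-butyldiphenylsilyloxy)methyl]-6-isopropyl-4-oxo-1-(propanoyloxy)cyclohex-2-en-5-yl (E)-4-(tert-butyldimethylsilyloxy)-2-methylbut-2-enoate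
Product: 29 (1S,5R,6S)-3-(hydroxymethyl)-6-isopropyl-4-oxo-1-(propanoyloxy)cyclohex-2-en-5-yl (E)-4-hydroxy-2-methylbut-2-enoate (CNP0285949.1)
Conditions: HF·pyridine, THF, polyethylene vessel, 0 °C → rt; aq. NaHCO3
Reagents that add atoms: none
Why: Fluoride cleavage of both primary silyl ethers, driven by the Si–F bond; the weakly acidic, non-basic medium should avoid acyl migration, loss of the C1 ester and epimerisation at C5.

## Compound list

1 | (R)-4-benzyl-1,3-oxazolidin-2-one | O=C1N[C@H](Cc2ccccc2)CO1 | starting material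
2 | 3-methylbutanoyl chloride (isovaleryl chloride) | CC(C)CC(Cl)=O | starting material
3 | (R)-4-benzyl-3-(3-methylbutanoyl)-1,3-oxazolidin-2-one | CC(C)CC(=O)N1[C@H](Cc2ccccc2)COC1=O | intermediate
4 | 2-(4-methoxybenzyloxy)acetaldehyde | COc1ccc(COCC=O)cc1 | starting material
5 | Z-dibutylboron enolate of 3 | CCCCB(CCCC)O/C(=C\C(C)C)N1[C@H](Cc2ccccc2)COC1=O | intermediate (not isolated)
6 | (R)-4-benzyl-3-[(2R,3R)-3-hydroxy-4-(4-methoxybenzyloxy)-2-isopropylbutanoyl]-1,3-oxazolidin-2-one | O=C1OC[C@@H](Cc2ccccc2)N1C(=O)[C@H](C(C)C)[C@@H](O)COCc1ccc(OC)cc1 | intermediate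
7 | (2R,3R)-3-hydroxy-N-methoxy-4-(4-methoxybenzyloxy)-N-methyl-2-isopropylbutanamide | CON(C)C(=O)[C@H](C(C)C)[C@@H](O)COCc1ccc(OC)cc1 | intermediate
8 | (2R,3R)-N-methoxy-4-(4-methoxybenzyloxy)-N-methyl-2-isopropyl-3-(triethylsilyloxy)butanamide | CON(C)C(=O)[C@H](C(C)C)[C@@H](O[Si](CC)(CC)CC)COCc1ccc(OC)cc1 | intermediate
9 | prop-2-yn-1-ol (propargyl alcohol) | C#CCO | starting material
10 | tert-butyl(diphenyl)(prop-2-yn-1-yloxy)silane | C#CCO[Si](c1ccccc1)(c1ccccc1)C(C)(C)C | intermediate
11 | lithium acetylide of 10 | [Li]C#CCO[Si](c1ccccc1)(c1ccccc1)C(C)(C)C | intermediate (not isolated)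
12 | (5R,6R)-1-(tert-butyldiphenylsilyloxy)-5-isopropyl-7-(4-methoxybenzyloxy)-6-(triethylsilyloxy)hept-2-yn-4-one | O=C(C#CCO[Si](c1ccccc1)(c1ccccc1)C(C)(C)C)[C@H](C(C)C)[C@@H](O[Si](CC)(CC)CC)COCc1ccc(OC)cc1 | intermediate
13 | (4R,5S,6R)-1-(tert-butyldiphenylsilyloxy)-5-isopropyl-7-(4-methoxybenzyloxy)-6-(triethylsilyloxy)hept-2-yn-4-ol | O[C@@H](C#CCO[Si](c1ccccc1)(c1ccccc1)C(C)(C)C)[C@H](C(C)C)[C@@H](O[Si](CC)(CC)CC)COCc1ccc(OC)cc1 | intermediate
14 | sodium alkenylaluminate from 13 (five-membered ring O–Al–C3=C2–C1, two 2-methoxyethoxy groups on aluminium) | COCCO[Al-]1(OCCOC)O[C@H]([C@H](C(C)C)[C@@H](O[Si](CC)(CC)CC)COCc2ccc(OC)cc2)C=C1CO[Si](c1ccccc1)(c1ccccc1)C(C)(C)C.[Na+] | intermediate (not isolated)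
15 | (2Z,4R,5S,6R)-1-(tert-butyldiphenylsilyloxy)-2-iodo-5-isopropyl-7-(4-methoxybenzyloxy)-6-(triethylsilyloxy)hept-2-en-4-ol | O[C@@H](/C=C(\I)CO[Si](c1ccccc1)(c1ccccc1)C(C)(C)C)[C@H](C(C)C)[C@@H](O[Si](CC)(CC)CC)COCc1ccc(OC)cc1 | intermediate
16 | (2Z,4R,5S,6R)-1-(tert-butyldiphenylsilyloxy)-2-iodo-5-isopropyl-7-(4-methoxybenzyloxy)-6-(triethylsilyloxy)hept-2-en-4-yl propanoate | CCC(=O)O[C@@H](/C=C(\I)CO[Si](c1ccccc1)(c1ccccc1)C(C)(C)C)[C@H](C(C)C)[C@@H](O[Si](CC)(CC)CC)COCc1ccc(OC)cc1 | intermediate
17 | (2R,3S,4R,5Z)-7-(tert-butyldiphenylsilyloxy)-1-hydroxy-6-iodo-3-isopropyl-2-(triethylsilyloxy)hept-5-en-4-yl propanoate | CCC(=O)O[C@@H](/C=C(\I)CO[Si](c1ccccc1)(c1ccccc1)C(C)(C)C)[C@H](C(C)C)[C@@H](O[Si](CC)(CC)CC)CO | intermediate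
18 | (2R,3S,4R,5Z)-7-(tert-butyldiphenylsilyloxy)-6-iodo-3-isopropyl-1-oxo-2-(triethylsilyloxy)hept-5-en-4-yl propanoate | CCC(=O)O[C@@H](/C=C(\I)CO[Si](c1ccccc1)(c1ccccc1)C(C)(C)C)[C@H](C(C)C)[C@@H](O[Si](CC)(CC)CC)C=O | intermediate
19 | alkenylchromium dichloride from 18 (trivalent chromium on C3) | CCC(=O)O[C@@H](/C=C(\[Cr](Cl)Cl)CO[Si](c1ccccc1)(c1ccccc1)C(C)(C)C)[C@H](C(C)C)[C@@H](O[Si](CC)(CC)CC)C=O | intermediate (not isolated)
20 | (1S,4R,5R,6S)-3-[(tert-butyldiphenylsilyloxy)methyl]-4-hydroxy-6-isopropyl-5-(triethylsilyloxy)cyclohex-2-en-1-yl propanoate (one C4 epimer shown) | CCC(=O)O[C@H]1C=C(CO[Si](c2ccccc2)(c2ccccc2)C(C)(C)C)[C@@H](O)[C@H](O[Si](CC)(CC)CC)[C@H]1C(C)C | intermediate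
21 | (1S,5R,6S)-3-[(tert-butyldiphenylsilyloxy)methyl]-6-isopropyl-4-oxo-5-(triethylsilyloxy)cyclohex-2-en-1-yl propanoate | CCC(=O)O[C@H]1C=C(CO[Si](c2ccccc2)(c2ccccc2)C(C)(C)C)C(=O)[C@H](O[Si](CC)(CC)CC)[C@H]1C(C)C | intermediate
22 | (1S,5R,6R)-3-[(tert-butyldiphenylsilyloxy)methyl]-5-hydroxy-6-isopropyl-4-oxocyclohex-2-en-1-yl propanoate | CCC(=O)O[C@H]1C=C(CO[Si](c2ccccc2)(c2ccccc2)C(C)(C)C)C(=O)[C@H](O)[C@H]1C(C)C | intermediate
23 | 2-(tert-butyldimethylsilyloxy)acetaldehyde | O=CCO[Si](C)(C)C(C)(C)C | starting material
24 | ethyl 2-(triphenyl-λ5-phosphanylidene)propanoate | CCOC(=O)C(C)=P(c1ccccc1)(c1ccccc1)c1ccccc1 | starting material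
25 | ethyl (E)-4-(tert-butyldimethylsilyloxy)-2-methylbut-2-enoate | CCOC(=O)/C(C)=C/CO[Si](C)(C)C(C)(C)C | intermediate
26 | (E)-4-(tert-butyldimethylsilyloxy)-2-methylbut-2-enoic acid | OC(=O)/C(C)=C/CO[Si](C)(C)C(C)(C)C | intermediate
27 | (E)-4-(tert-butyldimethylsilyloxy)-2-methylbut-2-enoic 2,4,6-trichlorobenzoic anhydride | O=C(OC(=O)c1c(Cl)cc(Cl)cc1Cl)/C(C)=C/CO[Si](C)(C)C(C)(C)C | intermediate (not isolated)
28 | (1S,5R,6S)-3-[(tert-butyldiphenylsilyloxy)methyl]-6-isopropyl-4-oxo-1-(propanoyloxy)cyclohex-2-en-5-yl (E)-4-(tert-butyldimethylsilyloxy)-2-methylbut-2-enoate | CCC(=O)O[C@H]1C=C(CO[Si](c2ccccc2)(c2ccccc2)C(C)(C)C)C(=O)[C@H](OC(=O)/C(C)=C/CO[Si](C)(C)C(C)(C)C)[C@H]1C(C)C | intermediate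
29 | (1S,5R,6S)-3-(hydroxymethyl)-6-isopropyl-4-oxo-1-(propanoyloxy)cyclohex-2-en-5-yl (E)-4-hydroxy-2-methylbut-2-enoate | CCC(=O)O[C@H]1C=C(CO)C(=O)[C@H](OC(=O)/C(C)=C/CO)[C@H]1C(C)C | target

## Step count and least certain steps

Total: 18 steps. Longest linear sequence: 15 steps (steps 1–4, 6–14, 17 and 18). Step 5 and steps 15–16 are side branches.

Step 12 (key step). The most likely failure is loss of iodine without ring closure: the alkenyl metal is protonated, or it eliminates the neighbouring C7 silyloxy group, before it reaches the aldehyde. Oligomerisation is possible if dilution is insufficient.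
- Fallback, from 13 back to 20: the C3–C4 bond is made between two molecules and the ring is closed at C2=C3 instead.
- Semihydrogenation of 13 over Pd/CaCO3 poisoned with Pb(OAc)2 (quinoline, H2) would give the Z allylic alcohol (2Z,4S,5S,6R)-1-(tert-butyldiphenylsilyloxy)-5-isopropyl-7-(4-methoxybenzyloxy)-6-(triethylsilyloxy)hept-2-en-4-ol F1.
- Propionylation as in step 9 would give its propanoate F2. DDQ as in step 10 would give the primary alcohol F3, and Dess–Martin oxidation the aldehyde F4.
- The alkenyl metal from tert-butyl[(2-bromoprop-2-en-1-yl)oxy]diphenylsilane F5 (from 2-bromoprop-2-en-1-ol, TBDPSCl and imidazole) would be added to F4 under intermolecular CrCl2/NiCl2 conditions. No ring has to form and the halide can be used in excess. This would give the diene F6 as both carbinol epimers.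
- Ring-closing metathesis with RuCl2(H2IMes)(=CH-C6H4-2-O-i-Pr), the second-generation Hoveyda–Grubbs catalyst, in toluene would join C2 to C3, expel the allyl silyl ether, and give 20.

Step 8. The alkenylaluminate 14 carries a silyloxy group on the carbon next to the C–Al bond. The most likely failure is elimination of that group to an allene, or simple protonation to the iodine-free alkene, if the mixture is warmed or iodination is slow.
- Fallback, from 13 back to 15: trans-hydrosilylation of 13 with Et3SiH and [Cp*Ru(MeCN)3]PF6 (a cationic complex of divalent ruthenium) in CH2Cl2 should place silicon on C3, the carbon distal to the free hydroxyl. The conditions are neutral and the C–Si bond does not eliminate. The product would be the alkenylsilane (2Z,4R,5S,6R)-1-(tert-butyldiphenylsilyloxy)-5-isopropyl-7-(4-methoxybenzyloxy)-2-(triethylsilyl)-6-(triethylsilyloxy)hept-2-en-4-ol F7.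
- Iododesilylation of F7 with N-iodosuccinimide in (CF3)2CHOH buffered with 2,6-lutidine, with retention, would give 15.

Step 7. The risk is poor facial selectivity if the C6 stereocentre opposes the (R,R) catalyst (a mismatched pair); the bulk at the α-carbon may also slow the reduction.
- Fallback, from 12 back to 16: reduction with the enantiomeric catalyst Ru[(S,S)-TsNCH(Ph)CH(Ph)NH](p-cymene), which would then be the matched case, should give the epimeric alcohol (4S,5S,6R)-1-(tert-butyldiphenylsilyloxy)-5-isopropyl-7-(4-methoxybenzyloxy)-6-(triethylsilyloxy)hept-2-yn-4-ol F8.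
- The conditions of step 8 would turn F8 into the iodo alcohol (2Z,4S,5S,6R)-1-(tert-butyldiphenylsilyloxy)-2-iodo-5-isopropyl-7-(4-methoxybenzyloxy)-6-(triethylsilyloxy)hept-2-en-4-ol F9.
- Mitsunobu esterification of F9 with propanoic acid (PPh3, DIAD, THF) would install the propanoate with inversion at C1 and give 16.

Step 17. The hindered α-ketol may react slowly with a conjugated, α-branched acyl donor. That leaves time for DMAP to epimerise C5 or to start elimination of the C1 ester from the γ-acyloxy enone.
- Fallback, from 22 back to 28: acylation of 22 with the small, unconjugated 2-(diethoxyphosphoryl)propanoic acid (EDC·HCl, catalytic DMAP, CH2Cl2) would give the phosphonate ester (1S,5R,6S)-3-[(tert-butyldiphenylsilyloxy)methyl]-6-isopropyl-4-oxo-1-(propanoyloxy)cyclohex-2-en-5-yl 2-(diethoxyphosphoryl)propanoate F10.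
- Horner–Wadsworth–Emmons reaction of F10 with the aldehyde 23 under LiCl/i-Pr2NEt in MeCN would build the E enoate on the ring and give 28.

## Further compounds

F1 | step 12 | (2Z,4S,5S,6R)-1-(tert-butyldiphenylsilyloxy)-5-isopropyl-7-(4-methoxybenzyloxy)-6-(triethylsilyloxy)hept-2-en-4-ol | O[C@@H](/C=C\CO[Si](c1ccccc1)(c1ccccc1)C(C)(C)C)[C@H](C(C)C)[C@@H](O[Si](CC)(CC)CC)COCc1ccc(OC)cc1
F2 | step 12 | (2Z,4S,5S,6R)-1-(tert-butyldiphenylsilyloxy)-5-isopropyl-7-(4-methoxybenzyloxy)-6-(triethylsilyloxy)hept-2-en-4-yl propanoate | CCC(=O)O[C@@H](/C=C\CO[Si](c1ccccc1)(c1ccccc1)C(C)(C)C)[C@H](C(C)C)[C@@H](O[Si](CC)(CC)CC)COCc1ccc(OC)cc1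
F3 | step 12 | (2R,3S,4S,5Z)-7-(tert-butyldiphenylsilyloxy)-1-hydroxy-3-isopropyl-2-(triethylsilyloxy)hept-5-en-4-yl propanoate | CCC(=O)O[C@@H](/C=C\CO[Si](c1ccccc1)(c1ccccc1)C(C)(C)C)[C@H](C(C)C)[C@@H](O[Si](CC)(CC)CC)CO
F4 | step 12 | (2R,3S,4S,5Z)-7-(tert-butyldiphenylsilyloxy)-3-isopropyl-1-oxo-2-(triethylsilyloxy)hept-5-en-4-yl propanoate | CCC(=O)O[C@@H](/C=C\CO[Si](c1ccccc1)(c1ccccc1)C(C)(C)C)[C@H](C(C)C)[C@@H](O[Si](CC)(CC)CC)C=O
F5 | step 12 | tert-butyl[(2-bromoprop-2-en-1-yl)oxy]diphenylsilane | C=C(Br)CO[Si](c1ccccc1)(c1ccccc1)C(C)(C)C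
F6 | step 12 | (3R,4R,5S,6S,7Z)-9-(tert-butyldiphenylsilyloxy)-2-[(tert-butyldiphenylsilyloxy)methyl]-3-hydroxy-5-isopropyl-4-(triethylsilyloxy)nona-1,7-dien-6-yl propanoate (one C3 epimer shown) | CCC(=O)O[C@@H](/C=C\CO[Si](c1ccccc1)(c1ccccc1)C(C)(C)C)[C@H](C(C)C)[C@@H](O[Si](CC)(CC)CC)[C@H](O)C(=C)CO[Si](c1ccccc1)(c1ccccc1)C(C)(C)C
F7 | step 8 | (2Z,4R,5S,6R)-1-(tert-butyldiphenylsilyloxy)-5-isopropyl-7-(4-methoxybenzyloxy)-2-(triethylsilyl)-6-(triethylsilyloxy)hept-2-en-4-ol | O[C@@H](/C=C(\[Si](CC)(CC)CC)CO[Si](c1ccccc1)(c1ccccc1)C(C)(C)C)[C@H](C(C)C)[C@@H](O[Si](CC)(CC)CC)COCc1ccc(OC)cc1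
F8 | step 7 | (4S,5S,6R)-1-(tert-butyldiphenylsilyloxy)-5-isopropyl-7-(4-methoxybenzyloxy)-6-(triethylsilyloxy)hept-2-yn-4-ol | O[C@H](C#CCO[Si](c1ccccc1)(c1ccccc1)C(C)(C)C)[C@H](C(C)C)[C@@H](O[Si](CC)(CC)CC)COCc1ccc(OC)cc1
F9 | step 7 | (2Z,4S,5S,6R)-1-(tert-butyldiphenylsilyloxy)-2-iodo-5-isopropyl-7-(4-methoxybenzyloxy)-6-(triethylsilyloxy)hept-2-en-4-ol | O[C@H](/C=C(\I)CO[Si](c1ccccc1)(c1ccccc1)C(C)(C)C)[C@H](C(C)C)[C@@H](O[Si](CC)(CC)CC)COCc1ccc(OC)cc1
F10 | step 17 | (1S,5R,6S)-3-[(tert-butyldiphenylsilyloxy)methyl]-6-isopropyl-4-oxo-1-(propanoyloxy)cyclohex-2-en-5-yl 2-(diethoxyphosphoryl)propanoate | CCC(=O)O[C@H]1C=C(CO[Si](c2ccccc2)(c2ccccc2)C(C)(C)C)C(=O)[C@H](OC(=O)C(C)P(=O)(OCC)OCC)[C@H]1C(C)C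
A1 | alternative 1 | 5-[(tert-butyldimethylsilyloxy)methyl]-7-isopropyl-2,3-dioxabicyclo[2.2.2]oct-5-ene, peroxide bridge anti to isopropyl | CC(C)[C@@H]1C[C@H]2OO[C@@H]1C=C2CO[Si](C)(C)C(C)(C)C
A2 | alternative 1 | (S)-2-[(tert-butyldimethylsilyloxy)methyl]-5-isopropylcyclohexa-1,3-diene | CC(C)[C@@H]1CC=C(CO[Si](C)(C)C(C)(C)C)C=C1
A3 | alternative 1 | 2-[(tert-butyldimethylsilyloxy)methyl]-4-hydroxy-5-isopropylcyclohex-2-en-1-one, hydroxyl trans to isopropyl | CC(C)[C@@H]1CC(=O)C(CO[Si](C)(C)C(C)(C)C)=C[C@H]1O
A4 | alternative 2 | 2-(tert-butyldimethylsilyloxy)-5-hydroxy-3-isopropyl-4-(4-methoxybenzyloxy)cyclohexan-1-one (one epimer at the new carbinol) | COc1ccc(cc1)CO[C@H]2[C@H](O)CC(=O)[C@H](O[Si](C)(C)C(C)(C)C)[C@H]2C(C)C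
A5 | alternative 2 | methyl 4-O-(tert-butyldimethylsilyl)-3,6-dideoxy-3-C-isopropyl-2-O-(4-methoxybenzyl)hex-5-enopyranoside, gulo arrangement at C2–C4 (anomeric configuration of no consequence) | CO[C@@H]1OC(=C)[C@H](O[Si](C)(C)C(C)(C)C)[C@@H](C(C)C)[C@H]1OCc1ccc(OC)cc1
A6 | alternative 3 | 4-(tert-butyldimethylsilyloxy)-2-[(tert-butyldiphenylsilyloxy)methyl]-6-hydroxy-5-isopropenylcyclohex-2-en-1-one, all three ring substituents trans | CC(C)(C)[Si](C)(C)O[C@@H]1C=C(CO[Si](c2ccccc2)(c2ccccc2)C(C)(C)C)C(=O)[C@H](O)[C@H]1C(C)=C
A7 | alternative 3 | (3Z)-5-(tert-butyldimethylsilyloxy)-3-[(tert-butyldiphenylsilyloxy)methyl]-7-methyl-2-oxoocta-3,6-dienal, single enantiomer as drawn | CC(C)=C[C@H](O[Si](C)(C)C(C)(C)C)/C=C(/CO[Si](c1ccccc1)(c1ccccc1)C(C)(C)C)C(=O)C=O
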